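**Strategy.** Ring atoms are numbered C1 (OAc), C2 (ethylidene), C3 (Cl), C4 (CMe2), C5 (Br), C6 (CH2). The cyclohexane is grown from a cyclopentane: in a 3-chloro-2-vinylbicyclo[3.1.0]hexan-2-ol, C6 bridges C1 and C5 as a cyclopropane. Ionisation of the tertiary carbinol at C2 (cyclopropylcarbinyl–homoallyl rearrangement) lets bromide cut the internal C1–C5 bond with inversion at C5, exploiting the homoallylic array C5(Br)–C6H2–C1=C2. One operation expands the five-membered ring to the six-membered ring, forges the neopentyl C5–Br bond that substitution cannot deliver, and leaves a 1-vinylcyclohexene whose epoxide opens 1,4 to the C1 acetate, Z-ethylidene and allylic bromide. The cyclopropane also steers the C3 chlorination.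

Key step: step 6

Remark: the locants of the bicyclo[3.1.0]hexanes 4–10 coincide with the target ring numbering (C6 = cyclopropane CH2). Compounds 1, 3, 8 and 13 are taken as commercial. The L-fructose-derived (ent-)Shi ketone is assumed to be available as a catalyst.

**Step 1**
Reactants: 1 4,4-dimethylcyclopent-2-en-1-one
Product: 2 (R)-4,4-dimethylcyclopent-2-en-1-ol
Conditions: (S)-Me-CBS (10 mol%), BH3·SMe2, THF, −30 °C; MeOH
Reagents that add atoms: none
Why: Corey–Bakshi–Shibata reduction, in which the oxazaborolidine treats the alkene arm as the large group and should deliver hydride to one carbonyl face in a 1,2-sense, setting the carbinol center as R.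

**Step 2**
Reactants: 2 (R)-4,4-dimethylcyclopent-2-en-1-ol; 3 diiodomethane
Product: 4 (1S,2R,5R)-4,4-dimethylbicyclo[3.1.0]hexan-2-ol
Conditions: Et2Zn, CH2I2, CH2Cl2, 0 °C to rt
Reagents that add atoms: diiodomethane, ICI
Why: Hydroxyl-directed Simmons–Smith (Furukawa) cyclopropanation, in which the zinc alkoxide should deliver CH2 to its own alkene face, so the cyclopropane forms cis to OH and both bridgehead centers (C1, C5) are fixed.

**Step 3**
Reactants: 4 (1S,2R,5R)-4,4-dimethylbicyclo[3.1.0]hexan-2-ol
Product: 5 (1S,5R)-4,4-dimethylbicyclo[3.1.0]hexan-2-one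
Conditions: Dess–Martin periodinane, CH2Cl2, rt
Reagents that add atoms: none
Why: Dess–Martin oxidation of a secondary alcohol under neutral conditions, which should leave the cyclopropane and the non-epimerisable bridgehead centers untouched.

**Step 4**
Reactants: 5 (1S,5R)-4,4-dimethylbicyclo[3.1.0]hexan-2-one
Product: 7 (1S,3S,5R)-3-chloro-4,4-dimethylbicyclo[3.1.0]hexan-2-one, via lithium enolate 6 (not isolated)
Conditions: LDA, THF, −78 °C; then added to TsCl, THF, −78 to 0 °C
Reagents that add atoms: p-toluenesulfonyl chloride, Cc1ccc(cc1)S(=O)(=O)Cl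
Why: Electrophilic α-chlorination of a ketone enolate, which can form only toward C3 (the cyclopropyl bridgehead H is not removed) and should take up chlorine on the convex face anti to the cyclopropane CH2, placing Cl trans to the three-membered ring.

**Step 5**
Reactants: 7 (1S,3S,5R)-3-chloro-4,4-dimethylbicyclo[3.1.0]hexan-2-one; 8 vinylmagnesium bromide
Product: 9 (1S,2R,3S,5R)-3-chloro-2-ethenyl-4,4-dimethylbicyclo[3.1.0]hexan-2-ol
Conditions: CeCl3, THF, −78 °C; pH 7 buffer
Reagents that add atoms: vinylmagnesium bromide, C=C[Mg]Br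
Why: Organocerium 1,2-addition to a hindered, enolisable α-chloro ketone, expected anti to the C–Cl bond (polar Felkin–Anh) so that OH lies cis to Cl and cannot close to an epoxide; the C2 configuration is erased in step 6.

**Step 6**
Reactants: 9 (1S,2R,3S,5R)-3-chloro-2-ethenyl-4,4-dimethylbicyclo[3.1.0]hexan-2-ol
Product: 11 (4R,6R)-4-bromo-6-chloro-1-ethenyl-5,5-dimethylcyclohex-1-ene, via allyl-cyclopropylcarbinyl cation 10 (not isolated)
Conditions: 48% aq HBr, ZnBr2 (cat.), Et2O, −15 to 0 °C; NaHCO3; used at once
Reagents that add atoms: hydrogen bromide, Br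
Why: Protonation and loss of water from the tertiary carbinol gives cation 10, stabilised both as an allyl and as a cyclopropylcarbinyl cation, and bromide then attacks bridgehead C5 from the side opposite the C1–C5 bond while that bond becomes the C1=C2 π bond. The closest known reaction is the Julia cyclopropylcarbinyl–homoallyl rearrangement in its ring-enlarging form (bicyclo[n.1.0]alkan-2-yl to cycloalk-3-enyl halide, as in the i-steroid rearrangement). No ring is closed: the six-membered ring appears when the bond shared by the five- and three-membered rings is cut, so the former cyclopropane CH2 becomes ring atom C6. The new stereocenter C5 is set by stereospecific backside opening (inversion), so it follows from the cyclopropane configuration fixed in step 2, and Br should end trans to the C3 chlorine. The step needs cleavage of the internal C1–C5 bond over the external C1–C6 bond and ring opening over simple capture at the allyl termini; positive charge is better carried by secondary C5 than by the primary CH2, and capture at the allyl termini is reversible whereas ring opening releases the cyclopropane strain and is not. The C3 chloride next to the cation should not ionise at this temperature.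

**Step 7**
Reactants: 11 (4R,6R)-4-bromo-6-chloro-1-ethenyl-5,5-dimethylcyclohex-1-ene
Product: 12 (1S,2S,4R,6S)-4-bromo-2-chloro-1-ethenyl-3,3-dimethyl-7-oxabicyclo[4.1.0]heptane
Conditions: ent-Shi ketone (L-fructose-derived, 30 mol%), Oxone, K2CO3, Bu4NHSO4, MeCN–DMM–aq. buffer pH 10.5, 0 °C
Reagents that add atoms: potassium peroxymonosulfate (Oxone), [K+].[O-]S(=O)(=O)OO
Why: Shi asymmetric epoxidation, in which the chiral dioxirane should epoxidise the trisubstituted ring alkene of the diene in preference to the vinyl group and, by catalyst control (each substrate face carries one axial group), deliver oxygen anti to the C3 chlorine so that C1–O is S.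

**Step 8**
Reactants: 12 (1S,2S,4R,6S)-4-bromo-2-chloro-1-ethenyl-3,3-dimethyl-7-oxabicyclo[4.1.0]heptane; 13 acetyl bromide
Product: 15 [(1S,2Z,3R,5R)-5-bromo-2-(2-bromoethylidene)-3-chloro-4,4-dimethylcyclohexyl] acetate (target), via bromohydrin 14 (not isolated)
Conditions: AcBr, CuBr (5 mol%), CH2Cl2, −40 to 0 °C
Reagents that add atoms: acetyl bromide, CC(=O)Br
Why: Acyl halide opening of a vinyl epoxide, in which trace HBr should cleave the tertiary allylic C2–O bond in the 1,4 (SN2') sense to bromohydrin 14, which acetyl bromide esterifies with regeneration of HBr; the C1–O bond is never broken, and reversible ionisation of the allylic bromide should settle on the Z isomer with CH2Br syn to C3 and Cl axial (least A1,3 strain).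

**Compound list**
1 | 4,4-dimethylcyclopent-2-en-1-one | O=C1C=CC(C)(C)C1 | starting material
2 | (R)-4,4-dimethylcyclopent-2-en-1-ol | O[C@H]1C=CC(C)(C)C1 | intermediate
3 | diiodomethane | ICI | starting material
4 | (1S,2R,5R)-4,4-dimethylbicyclo[3.1.0]hexan-2-ol (OH cis to cyclopropane) | O[C@@H]1CC(C)(C)[C@@H]2C[C@H]12 | intermediate
5 | (1S,5R)-4,4-dimethylbicyclo[3.1.0]hexan-2-one | O=C1CC(C)(C)[C@@H]2C[C@H]12 | intermediate
6 | lithium (1S,5R)-4,4-dimethylbicyclo[3.1.0]hex-2-en-2-olate | [Li+].[O-]C1=CC(C)(C)[C@@H]2C[C@H]12 | intermediate (not isolated)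
7 | (1S,3S,5R)-3-chloro-4,4-dimethylbicyclo[3.1.0]hexan-2-one (Cl trans to cyclopropane CH2) | O=C1[C@@H](Cl)C(C)(C)[C@@H]2C[C@H]12 | intermediate
8 | vinylmagnesium bromide | C=C[Mg]Br | starting material
9 | (1S,2R,3S,5R)-3-chloro-2-ethenyl-4,4-dimethylbicyclo[3.1.0]hexan-2-ol (OH cis to Cl) | O[C@@]1(C=C)[C@@H](Cl)C(C)(C)[C@@H]2C[C@H]12 | intermediate
10 | (1R,3R,5R)-3-chloro-2-ethenyl-4,4-dimethylbicyclo[3.1.0]hexan-2-ylium (allyl-cyclopropylcarbinyl cation) | C=C[C+]1[C@@H](Cl)C(C)(C)[C@@H]2C[C@H]12 | intermediate (not isolated)
11 | (4R,6R)-4-bromo-6-chloro-1-ethenyl-5,5-dimethylcyclohex-1-ene (Br trans to Cl) | C=CC1=CC[C@@H](Br)C(C)(C)[C@@H]1Cl | intermediate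
12 | (1S,2S,4R,6S)-4-bromo-2-chloro-1-ethenyl-3,3-dimethyl-7-oxabicyclo[4.1.0]heptane (oxirane O cis to Br, trans to Cl) | C=C[C@]12O[C@H]1C[C@@H](Br)C(C)(C)[C@@H]2Cl | intermediate
13 | acetyl bromide | CC(=O)Br | starting material
14 | (1S,2Z,3R,5R)-5-bromo-2-(2-bromoethylidene)-3-chloro-4,4-dimethylcyclohexan-1-ol | O[C@H]1C[C@@H](Br)C(C)(C)[C@H](Cl)/C1=C\CBr | intermediate (not isolated)
15 | [(1S,2Z,3R,5R)-5-bromo-2-(2-bromoethylidene)-3-chloro-4,4-dimethylcyclohexyl] acetate | CC(=O)O[C@H]1C[C@@H](Br)C(C)(C)[C@H](Cl)/C1=C\CBr | target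

**Total step count:** 8
**Longest linear sequence:** 8 steps (1 → 15)

**Steps most likely to fail**

1. Step 6 (key step). Bromide may be captured at the exocyclic allyl terminus without ring opening. The external C1–C6 cyclopropane bond may cleave instead of the internal one. A methyl group may shift from C4 toward the developing charge at C5. HBr may add to the product diene. Fallback, from 7 back to 11: ethynylmagnesium bromide/CeCl3 is added to 7 to give the propargylic carbinol (1S,2S,3S,5R)-3-chloro-2-ethynyl-4,4-dimethylbicyclo[3.1.0]hexan-2-ol F1. Its cation is less stabilised by the alkynyl group, so cyclopropane participation should dominate, and HBr/ZnBr2 should give the enyne (4R,6R)-4-bromo-6-chloro-1-ethynyl-5,5-dimethylcyclohex-1-ene F2, which adds HBr less readily than a diene. Lindlar semihydrogenation (H2, Pd/CaCO3–Pb, quinoline) then gives 11.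

2. Step 7. The catalyst and substrate may be mismatched, giving poor facial discrimination. The chlorine-deactivated ring alkene may react sluggishly, or the vinyl group may be epoxidised in competition. Fallback, from 11 back to 15, with C1 set by ketone reduction instead of epoxidation: mCPBA epoxidation without regard to the face gives 12 together with its oxirane-face isomer (1R,2S,4R,6R)-4-bromo-2-chloro-1-ethenyl-3,3-dimethyl-7-oxabicyclo[4.1.0]heptane F3. Aqueous HBr/CuBr opens both 1,4 to 14 and its C1 epimer (1R,2Z,3R,5R)-5-bromo-2-(2-bromoethylidene)-3-chloro-4,4-dimethylcyclohexan-1-ol F4. Dess–Martin oxidation converges both on the enone (2Z,3R,5R)-5-bromo-2-(2-bromoethylidene)-3-chloro-4,4-dimethylcyclohexan-1-one F5, whose geometry is the thermodynamically preferred one. (R)-Me-CBS/catecholborane reduction should return 14 by reagent control, and amine-free acetylation (Ac2O, cat. Sc(OTf)3) gives 15.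

3. Step 8. The epoxide may open at the wrong carbon, bromide may stay at the tertiary position, halides may scramble at C3, or the allylic C1–O bond may ionise under HBr with loss of configuration and olefin geometry. Fallback, from 12 back to 15: the two events are separated. Anhydrous MgBr2·OEt2 (Et2O, −20 °C) opens 12 to bromohydrin 14, which is isolated and, if needed, equilibrated to the Z allylic bromide with LiBr in acetone. It is then acetylated without amine or Brønsted acid (Ac2O, cat. Sc(OTf)3, MeCN, −20 °C) to give 15.

**Further compounds**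
F1 | step 6 | (1S,2S,3S,5R)-3-chloro-2-ethynyl-4,4-dimethylbicyclo[3.1.0]hexan-2-ol | O[C@@]1(C#C)[C@@H](Cl)C(C)(C)[C@@H]2C[C@H]12
F2 | step 6 | (4R,6R)-4-bromo-6-chloro-1-ethynyl-5,5-dimethylcyclohex-1-ene | C#CC1=CC[C@@H](Br)C(C)(C)[C@@H]1Cl
F3 | step 7 | (1R,2S,4R,6R)-4-bromo-2-chloro-1-ethenyl-3,3-dimethyl-7-oxabicyclo[4.1.0]heptane | C=C[C@@]12O[C@@H]1C[C@@H](Br)C(C)(C)[C@@H]2Cl
F4 | step 7 | (1R,2Z,3R,5R)-5-bromo-2-(2-bromoethylidene)-3-chloro-4,4-dimethylcyclohexan-1-ol | O[C@@H]1C[C@@H](Br)C(C)(C)[C@H](Cl)/C1=C\CBr
F5 | step 7 | (2Z,3R,5R)-5-bromo-2-(2-bromoethylidene)-3-chloro-4,4-dimethylcyclohexan-1-one | O=C1C[C@@H](Br)C(C)(C)[C@H](Cl)/C1=C\CBr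
F0 | step 8 | none | none
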